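**Plan**
- Ring C is cut at O1–C2 and C2–C3 (C2 comes from DMF dimethyl acetal) and then at C4–C4a, leaving a ring A aryllithium and the Weinreb amide of 4-hydroxyphenylacetic acid (ring B, C3, C4).
- Ring A is cut at C5–C6, C7–C8 and C4a–C5 into a 2-prenyl-3-silyloxycyclobutenone (C5, C8, C8a, C4a) and a chiral siloxyalkyne (C6, C7 and the hydroxyalkyl chain).
- This works because ring A is hexasubstituted, with oxygen on C5, C7 and C8a alternating with carbon on C6, C8 and C4a; a ketene carbonyl, an ynol ether and a 3-oxycyclobutenone supply exactly these three oxygens.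
- Forward: both partners are made from esters by Kowalski homologation, ring A is formed by benzannulation, its only free hydroxyl (O5) is methylated, the aryl silyl ethers are exchanged for MOM ethers, C4a is lithiated and acylated, and ring C closes last during acidic deprotection.
- The single stereocentre, (S) at the side-chain carbinol, is set by Noyori hydrogenation of methyl 4-methyl-3-oxopentanoate and never sits next to an activating group afterwards.

Key step: step 6

Remark: atom labels (O1, C2 to C8a) follow chromen-4-one numbering of the target. Ketene is taken from pyrolysis of acetone in a ketene generator. The enaminone of step 13 and the transient centres of the cyclobutenone and hemiaminal intermediates are taken as isomer mixtures, since all converge.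

**Step 1**
Reactants: 1 methyl 4-methyl-3-oxopentanoate
Product: 2 methyl (3S)-3-hydroxy-4-methylpentanoate
Conditions: H2 (50 bar), RuCl2[(R)-BINAP] (cat.), MeOH, 50 °C
Reagents that add atoms: none
Why: Noyori asymmetric hydrogenation of a β-keto ester delivers hydrogen to the same face as in the reduction of methyl acetoacetate to the (R)-alcohol with (R)-BINAP, which is named S here because isopropyl outranks CH2CO2Me, and this sets the only stereocentre of the target.

**Step 2**
Reactants: 2 methyl (3S)-3-hydroxy-4-methylpentanoate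
Product: 3 methyl (3S)-3-(tert-butyldimethylsilyloxy)-4-methylpentanoate
Conditions: TBSCl, imidazole, DMF, rt
Reagents that add atoms: tert-butyldimethylsilyl chloride, CC(C)(C)[Si](C)(C)Cl
Why: Standard silylation of a secondary alcohol gives an ether that withstands the strong bases and heat of the following steps.

**Step 3**
Reactants: 3 methyl (3S)-3-(tert-butyldimethylsilyloxy)-4-methylpentanoate
Product: 6 (3S)-3-(tert-butyldimethylsilyloxy)-2-methyl-6-(triisopropylsilyloxy)hex-5-yne, via lithium dibromoenolate 4 (not isolated), via lithium ynolate 5 (not isolated)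
Conditions: CH2Br2, lithium 2,2,6,6-tetramethylpiperidide (from the amine and n-BuLi), THF, −78 °C; LiN(SiMe3)2, −78 → −20 °C; n-BuLi, −78 °C → rt; TIPSOTf (excess), −78 → 0 °C
Reagents that add atoms: dibromomethane, BrCBr; triisopropylsilyl trifluoromethanesulfonate, CC(C)[Si](OS(=O)(=O)C(F)(F)F)(C(C)C)C(C)C
Why: Kowalski ester homologation stopped at the ynolate: LiCHBr2 adds to the ester, the dibromomethyl ketone is enolised on the bromine side to 4 (so the β-silyloxy group cannot eliminate), bromine–lithium exchange triggers the 1,2-shift to 5, and the bulky silyl triflate silylates oxygen, leaving the stereocentre untouched.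

**Step 4**
Reactants: 7 methyl 4-methylpent-3-enoate
Product: 10 5-methyl-1-(triisopropylsilyloxy)hex-4-en-1-yne, via lithium dibromoenolate 8 (not isolated), via lithium ynolate 9 (not isolated)
Conditions: CH2Br2, lithium 2,2,6,6-tetramethylpiperidide (from the amine and n-BuLi), THF, −78 °C; LiN(SiMe3)2, −78 → −20 °C; n-BuLi, −78 °C → rt; TIPSOTf (excess), −78 → 0 °C
Reagents that add atoms: dibromomethane, BrCBr; triisopropylsilyl trifluoromethanesulfonate, CC(C)[Si](OS(=O)(=O)C(F)(F)F)(C(C)C)C(C)C
Why: The same Kowalski homologation and O-silylation applies, with addition of LiCHBr2 at −78 °C expected to outrun α-deprotonation of the β,γ-unsaturated ester.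

**Step 5**
Reactants: 10 5-methyl-1-(triisopropylsilyloxy)hex-4-en-1-yne
Product: 11 2-(3-methylbut-2-enyl)-3-(triisopropylsilyloxy)cyclobut-2-en-1-one
Conditions: ketene (gas, from pyrolysis of acetone), CH2Cl2, 0 °C
Reagents that add atoms: ketene, C=C=O
Why: Thermal [2+2] cycloaddition of ketene with an electron-rich ynol ether, in which the prenyl-bearing alkyne carbon attacks the ketene carbonyl carbon, places the silyloxy group at C3 of the cyclobutenone.

**Step 6**
Reactants: 11 2-(3-methylbut-2-enyl)-3-(triisopropylsilyloxy)cyclobut-2-en-1-one and 6 (3S)-3-(tert-butyldimethylsilyloxy)-2-methyl-6-(triisopropylsilyloxy)hex-5-yne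
Product: 16 2-[(2S)-2-(tert-butyldimethylsilyloxy)-3-methylbutyl]-4-(3-methylbut-2-enyl)-3,5-bis(triisopropylsilyloxy)phenol, via vinylketene 12 (not isolated), via 4-vinylcyclobutenone 13 (not isolated), via dienylketene 14 (not isolated), via cyclohexa-2,4-dienone 15 (not isolated)
Conditions: toluene, 80 °C, then 110 °C (near-equimolar partners)
Reagents that add atoms: none
Why: Four-electron electrocyclic opening of 11 gives vinylketene 12, whose carbonyl carbon (future C5) is attacked by the chain-bearing carbon of ynol ether 6 (C6) while the oxygen-bearing alkyne carbon (C7) bonds to the ketene α-carbon (C8), giving 13 by [2+2] cycloaddition. Compound 13 reopens to dienylketene 14, which closes ring A by thermal disrotatory six-electron electrocyclisation between C5 and the CH2 terminus C4a to give dienone 15, and tautomerisation delivers phenol 16. The closest known reaction is the Danheiser benzannulation of cyclobutenones with siloxyalkynes, including 3-silyloxycyclobutenones that lead to phloroglucinol derivatives. No stereocentre is formed, since the quaternary carbon of 13 is transient and the (S)-carbinol centre has no acidifying neighbour. The step needs regiocontrol in the ketene–alkyne addition, which the polarisation of the siloxyalkyne by its oxygen secures, so that the chiral chain lands ortho and the alkyne-derived silyloxy group meta to the new hydroxyl. It also needs the phenol not to be acylated by surplus vinylketene, which the near-equimolar stoichiometry should ensure.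

**Step 7**
Reactants: 16 2-[(2S)-2-(tert-butyldimethylsilyloxy)-3-methylbutyl]-4-(3-methylbut-2-enyl)-3,5-bis(triisopropylsilyloxy)phenol
Product: 17 2-[(2S)-2-(tert-butyldimethylsilyloxy)-3-methylbutyl]-1-methoxy-4-(3-methylbut-2-enyl)-3,5-bis(triisopropylsilyloxy)benzene
Conditions: MeI, K2CO3, acetone, 50 °C
Reagents that add atoms: iodomethane, CI
Why: Williamson O-methylation of the single free phenol (O5) in dry acetone should leave the aryl triisopropylsilyl ethers intact.

**Step 8**
Reactants: 17 2-[(2S)-2-(tert-butyldimethylsilyloxy)-3-methylbutyl]-1-methoxy-4-(3-methylbut-2-enyl)-3,5-bis(triisopropylsilyloxy)benzene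
Product: 18 4-[(2S)-2-(tert-butyldimethylsilyloxy)-3-methylbutyl]-5-methoxy-2-(3-methylbut-2-enyl)benzene-1,3-diol
Conditions: Bu4NF, AcOH, THF, 0 °C → rt
Reagents that add atoms: none
Why: Fluoride cleavage of aryl silyl ethers is much faster than that of the hindered secondary alkyl TBS ether because phenoxide is the better leaving group, and the acetic acid buffer protects the electron-rich diphenol.

**Step 9**
Reactants: 18 4-[(2S)-2-(tert-butyldimethylsilyloxy)-3-methylbutyl]-5-methoxy-2-(3-methylbut-2-enyl)benzene-1,3-diol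
Product: 19 2-[(2S)-2-(tert-butyldimethylsilyloxy)-3-methylbutyl]-1-methoxy-3,5-bis(methoxymethoxy)-4-(3-methylbut-2-enyl)benzene
Conditions: NaH, MOMCl, DMF, 0 °C → rt
Reagents that add atoms: chloromethyl methyl ether, COCCl
Why: Williamson-type alkylation of both phenoxides installs MOM ethers, which serve as directing groups for the ortho-lithiation of step 12 and as acid-labile protection.

**Step 10**
Reactants: 20 4-hydroxyphenylacetic acid
Product: 21 2-(4-hydroxyphenyl)-N-methoxy-N-methylacetamide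
Conditions: MeNH(OMe)·HCl, EDC·HCl, HOBt (cat.), N-methylmorpholine, CH2Cl2, 0 °C → rt
Reagents that add atoms: N,O-dimethylhydroxylamine hydrochloride, CNOC.Cl
Why: Carbodiimide amide coupling gives the Weinreb amide, the amine outcompeting the phenol for the active ester.

**Step 11**
Reactants: 21 2-(4-hydroxyphenyl)-N-methoxy-N-methylacetamide
Product: 22 N-methoxy-2-[4-(methoxymethoxy)phenyl]-N-methylacetamide
Conditions: MOMCl, i-Pr2NEt, CH2Cl2, 0 °C → rt
Reagents that add atoms: chloromethyl methyl ether, COCCl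
Why: MOM protection of the phenol removes the acidic OH before step 12 and gives ring B the same acid-labile group as ring A.

**Step 12**
Reactants: 19 2-[(2S)-2-(tert-butyldimethylsilyloxy)-3-methylbutyl]-1-methoxy-3,5-bis(methoxymethoxy)-4-(3-methylbut-2-enyl)benzene and 22 N-methoxy-2-[4-(methoxymethoxy)phenyl]-N-methylacetamide
Product: 25 1-{3-[(2S)-2-(tert-butyldimethylsilyloxy)-3-methylbutyl]-2-methoxy-4,6-bis(methoxymethoxy)-5-(3-methylbut-2-enyl)phenyl}-2-[4-(methoxymethoxy)phenyl]ethan-1-one, via aryllithium 23 (not isolated), via lithium hemiaminal 24 (not isolated)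
Conditions: n-BuLi, THF, 0 °C; then 22, −78 → 0 °C; then H2O
Reagents that add atoms: none
Why: Directed ortho-metalation followed by Weinreb ketone synthesis: n-BuLi removes the only ring hydrogen (C4a), flanked and coordinated by the C5 methoxy and C8a methoxymethoxy groups, to give 23, which adds to 22 to form the chelated adduct 24 that releases the ketone only on work-up (C4–C4a bond).

**Step 13**
Reactants: 25 1-{3-[(2S)-2-(tert-butyldimethylsilyloxy)-3-methylbutyl]-2-methoxy-4,6-bis(methoxymethoxy)-5-(3-methylbut-2-enyl)phenyl}-2-[4-(methoxymethoxy)phenyl]ethan-1-one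
Product: 26 1-{3-[(2S)-2-(tert-butyldimethylsilyloxy)-3-methylbutyl]-2-methoxy-4,6-bis(methoxymethoxy)-5-(3-methylbut-2-enyl)phenyl}-3-(dimethylamino)-2-[4-(methoxymethoxy)phenyl]prop-2-en-1-one
Conditions: Me2NCH(OMe)2, toluene, 100 °C
Reagents that add atoms: N,N-dimethylformamide dimethyl acetal, COC(OC)N(C)C
Why: Enaminone formation by condensation of the activated benzylic methylene of a deoxybenzoin with DMF dimethyl acetal installs C2 while all phenols are masked and so cannot be O-methylated by the reagent.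

**Step 14**
Reactants: 26 1-{3-[(2S)-2-(tert-butyldimethylsilyloxy)-3-methylbutyl]-2-methoxy-4,6-bis(methoxymethoxy)-5-(3-methylbut-2-enyl)phenyl}-3-(dimethylamino)-2-[4-(methoxymethoxy)phenyl]prop-2-en-1-one
Product: 29 7-hydroxy-6-[(2S)-2-hydroxy-3-methylbutyl]-3-(4-hydroxyphenyl)-5-methoxy-8-(3-methylbut-2-enyl)chromen-4-one, via tris-phenol enaminone 27 (not isolated), via silyl ether isoflavone 28 (not isolated)
Conditions: 3 M aq HCl, MeOH, 45 °C
Reagents that add atoms: none
Why: Acidic cleavage of the three aryl MOM acetals gives 27, whose C8a hydroxyl adds to the protonated enaminone and expels dimethylamine (the standard enaminone route to chromones, closing ring C) to give 28, and the same medium removes the TBS ether, while the C5 methyl ether blocks closure at the other ortho oxygen and the homobenzylic carbinol centre cannot ionise or epimerise.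

**Compound list**
1 | methyl 4-methyl-3-oxopentanoate | COC(=O)CC(=O)C(C)C | starting material
2 | methyl (3S)-3-hydroxy-4-methylpentanoate | COC(=O)C[C@H](O)C(C)C | intermediate
3 | methyl (3S)-3-(tert-butyldimethylsilyloxy)-4-methylpentanoate | COC(=O)C[C@H](O[Si](C)(C)C(C)(C)C)C(C)C | intermediate
4 | lithium (4S)-1,1-dibromo-4-(tert-butyldimethylsilyloxy)-5-methylhex-1-en-2-olate | [Li]OC(=C(Br)Br)C[C@H](O[Si](C)(C)C(C)(C)C)C(C)C | intermediate (not isolated)
5 | lithium (4S)-4-(tert-butyldimethylsilyloxy)-5-methylhex-1-yn-1-olate | [Li]OC#CC[C@H](O[Si](C)(C)C(C)(C)C)C(C)C | intermediate (not isolated)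
6 | (3S)-3-(tert-butyldimethylsilyloxy)-2-methyl-6-(triisopropylsilyloxy)hex-5-yne | CC(C)[Si](C(C)C)(C(C)C)OC#CC[C@H](O[Si](C)(C)C(C)(C)C)C(C)C | intermediate
7 | methyl 4-methylpent-3-enoate | COC(=O)CC=C(C)C | starting material
8 | lithium 1,1-dibromo-5-methylhexa-1,4-dien-2-olate | [Li]OC(=C(Br)Br)CC=C(C)C | intermediate (not isolated)
9 | lithium 5-methylhex-4-en-1-yn-1-olate | [Li]OC#CCC=C(C)C | intermediate (not isolated)
10 | 5-methyl-1-(triisopropylsilyloxy)hex-4-en-1-yne | CC(C)[Si](C(C)C)(C(C)C)OC#CCC=C(C)C | intermediate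
11 | 2-(3-methylbut-2-enyl)-3-(triisopropylsilyloxy)cyclobut-2-en-1-one | O=C1CC(O[Si](C(C)C)(C(C)C)C(C)C)=C1CC=C(C)C | intermediate
12 | 2-(3-methylbut-2-enyl)-3-(triisopropylsilyloxy)buta-1,3-dien-1-one | O=C=C(CC=C(C)C)C(O[Si](C(C)C)(C(C)C)C(C)C)=C | intermediate (not isolated)
13 | 2-[(2S)-2-(tert-butyldimethylsilyloxy)-3-methylbutyl]-4-(3-methylbut-2-enyl)-3-(triisopropylsilyloxy)-4-[1-(triisopropylsilyloxy)ethenyl]cyclobut-2-en-1-one (both configurations at C4) | O=C1C(C[C@H](O[Si](C)(C)C(C)(C)C)C(C)C)=C(O[Si](C(C)C)(C(C)C)C(C)C)C1(CC=C(C)C)C(O[Si](C(C)C)(C(C)C)C(C)C)=C | intermediate (not isolated)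
14 | (3E)-2-[(2S)-2-(tert-butyldimethylsilyloxy)-3-methylbutyl]-4-(3-methylbut-2-enyl)-3,5-bis(triisopropylsilyloxy)hexa-1,3,5-trien-1-one (C2 and C5 cis) | O=C=C(C[C@H](O[Si](C)(C)C(C)(C)C)C(C)C)/C(O[Si](C(C)C)(C(C)C)C(C)C)=C(CC=C(C)C)\C(O[Si](C(C)C)(C(C)C)C(C)C)=C | intermediate (not isolated)
15 | 2-[(2S)-2-(tert-butyldimethylsilyloxy)-3-methylbutyl]-4-(3-methylbut-2-enyl)-3,5-bis(triisopropylsilyloxy)cyclohexa-2,4-dien-1-one | O=C1CC(O[Si](C(C)C)(C(C)C)C(C)C)=C(CC=C(C)C)C(O[Si](C(C)C)(C(C)C)C(C)C)=C1C[C@H](O[Si](C)(C)C(C)(C)C)C(C)C | intermediate (not isolated)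
16 | 2-[(2S)-2-(tert-butyldimethylsilyloxy)-3-methylbutyl]-4-(3-methylbut-2-enyl)-3,5-bis(triisopropylsilyloxy)phenol | Oc1cc(O[Si](C(C)C)(C(C)C)C(C)C)c(CC=C(C)C)c(O[Si](C(C)C)(C(C)C)C(C)C)c1C[C@H](O[Si](C)(C)C(C)(C)C)C(C)C | intermediate
17 | 2-[(2S)-2-(tert-butyldimethylsilyloxy)-3-methylbutyl]-1-methoxy-4-(3-methylbut-2-enyl)-3,5-bis(triisopropylsilyloxy)benzene | COc1cc(O[Si](C(C)C)(C(C)C)C(C)C)c(CC=C(C)C)c(O[Si](C(C)C)(C(C)C)C(C)C)c1C[C@H](O[Si](C)(C)C(C)(C)C)C(C)C | intermediate
18 | 4-[(2S)-2-(tert-butyldimethylsilyloxy)-3-methylbutyl]-5-methoxy-2-(3-methylbut-2-enyl)benzene-1,3-diol | COc1cc(O)c(CC=C(C)C)c(O)c1C[C@H](O[Si](C)(C)C(C)(C)C)C(C)C | intermediate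
19 | 2-[(2S)-2-(tert-butyldimethylsilyloxy)-3-methylbutyl]-1-methoxy-3,5-bis(methoxymethoxy)-4-(3-methylbut-2-enyl)benzene | COc1cc(OCOC)c(CC=C(C)C)c(OCOC)c1C[C@H](O[Si](C)(C)C(C)(C)C)C(C)C | intermediate
20 | 4-hydroxyphenylacetic acid | OC(=O)Cc1ccc(O)cc1 | starting material
21 | 2-(4-hydroxyphenyl)-N-methoxy-N-methylacetamide | CON(C)C(=O)Cc1ccc(O)cc1 | intermediate
22 | N-methoxy-2-[4-(methoxymethoxy)phenyl]-N-methylacetamide | CON(C)C(=O)Cc1ccc(OCOC)cc1 | intermediate
23 | {3-[(2S)-2-(tert-butyldimethylsilyloxy)-3-methylbutyl]-2-methoxy-4,6-bis(methoxymethoxy)-5-(3-methylbut-2-enyl)phenyl}lithium | COc1c([Li])c(OCOC)c(CC=C(C)C)c(OCOC)c1C[C@H](O[Si](C)(C)C(C)(C)C)C(C)C | intermediate (not isolated)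
24 | lithium alkoxide of the N-methoxy-N-methyl hemiaminal formed from 23 and 22 (both configurations at the carbinolamine carbon) | COc1c(C(O[Li])(Cc2ccc(OCOC)cc2)N(C)OC)c(OCOC)c(CC=C(C)C)c(OCOC)c1C[C@H](O[Si](C)(C)C(C)(C)C)C(C)C | intermediate (not isolated)
25 | 1-{3-[(2S)-2-(tert-butyldimethylsilyloxy)-3-methylbutyl]-2-methoxy-4,6-bis(methoxymethoxy)-5-(3-methylbut-2-enyl)phenyl}-2-[4-(methoxymethoxy)phenyl]ethan-1-one | COc1c(C(=O)Cc2ccc(OCOC)cc2)c(OCOC)c(CC=C(C)C)c(OCOC)c1C[C@H](O[Si](C)(C)C(C)(C)C)C(C)C | intermediate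
26 | 1-{3-[(2S)-2-(tert-butyldimethylsilyloxy)-3-methylbutyl]-2-methoxy-4,6-bis(methoxymethoxy)-5-(3-methylbut-2-enyl)phenyl}-3-(dimethylamino)-2-[4-(methoxymethoxy)phenyl]prop-2-en-1-one (double-bond isomers) | COc1c(C(=O)C(=CN(C)C)c2ccc(OCOC)cc2)c(OCOC)c(CC=C(C)C)c(OCOC)c1C[C@H](O[Si](C)(C)C(C)(C)C)C(C)C | intermediate
27 | 1-{3-[(2S)-2-(tert-butyldimethylsilyloxy)-3-methylbutyl]-4,6-dihydroxy-2-methoxy-5-(3-methylbut-2-enyl)phenyl}-3-(dimethylamino)-2-(4-hydroxyphenyl)prop-2-en-1-one | COc1c(C(=O)C(=CN(C)C)c2ccc(O)cc2)c(O)c(CC=C(C)C)c(O)c1C[C@H](O[Si](C)(C)C(C)(C)C)C(C)C | intermediate (not isolated)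
28 | 6-[(2S)-2-(tert-butyldimethylsilyloxy)-3-methylbutyl]-7-hydroxy-3-(4-hydroxyphenyl)-5-methoxy-8-(3-methylbut-2-enyl)chromen-4-one | COc1c(C[C@H](O[Si](C)(C)C(C)(C)C)C(C)C)c(O)c(CC=C(C)C)c2occ(-c3ccc(O)cc3)c(=O)c12 | intermediate (not isolated)
29 | 7-hydroxy-6-[(2S)-2-hydroxy-3-methylbutyl]-3-(4-hydroxyphenyl)-5-methoxy-8-(3-methylbut-2-enyl)chromen-4-one | COc1c(C[C@H](O)C(C)C)c(O)c(CC=C(C)C)c2occ(-c3ccc(O)cc3)c(=O)c12 | target

**Step count**
Total: 14 steps. Longest linear sequence: 10 steps (1 → 2 → 3 → 6 → 16 → 17 → 18 → 19 → 25 → 26 → 29).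

**Steps most likely to fail**

Step 6. The [2+2] addition between the fully substituted ketene terminus of 12 and the hindered alkyne 6 may be slowed by the two triisopropylsilyl groups. Dimerisation of the vinylketene or acylation of the product phenol by it would then take over. The fallback keeps the benzannulation but leaves the prenyl group out of the cascade and adds it afterwards. It sets out from 6. Commercial cyclobutane-1,3-dione is O-silylated (TIPSOTf, Et3N, CH2Cl2, −78 °C) to 3-(triisopropylsilyloxy)cyclobut-2-en-1-one F1, whose unsubstituted vinylketene is the usual uncrowded partner in this reaction. Heating F1 with 6 in toluene should give 2-[(2S)-2-(tert-butyldimethylsilyloxy)-3-methylbutyl]-3,5-bis(triisopropylsilyloxy)phenol F2. Methylation (MeI, K2CO3, acetone) gives 2-[(2S)-2-(tert-butyldimethylsilyloxy)-3-methylbutyl]-1-methoxy-3,5-bis(triisopropylsilyloxy)benzene F3. Buffered Bu4NF gives 4-[(2S)-2-(tert-butyldimethylsilyloxy)-3-methylbutyl]-5-methoxybenzene-1,3-diol F4, and NaH/MOMCl gives 2-[(2S)-2-(tert-butyldimethylsilyloxy)-3-methylbutyl]-1-methoxy-3,5-bis(methoxymethoxy)benzene F5. Lithiation of F5 with n-BuLi should occur at the position between the two methoxymethoxy groups (C8), the most strongly directed site. Transmetalation with CuI and alkylation with prenyl bromide then returns to the route at 19.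

Step 12. Proton transfer from the benzylic, amide-activated CH2 of 22 to the hindered aryllithium may compete with acyl transfer and simply return 19. The fallback forms the bond to ring B by cross-coupling instead of carrying it in the acyl donor. It sets out from 23. Acylation with the much less acidic N-methoxy-N-methylacetamide (THF, −78 → 0 °C) gives 1-{3-[(2S)-2-(tert-butyldimethylsilyloxy)-3-methylbutyl]-2-methoxy-4,6-bis(methoxymethoxy)-5-(3-methylbut-2-enyl)phenyl}ethan-1-one F6. Palladium-catalysed α-arylation of this methyl ketone with commercial 1-bromo-4-(methoxymethoxy)benzene (Pd2(dba)3, a zerovalent palladium source, XPhos, NaOt-Bu, toluene, 80 °C) comes back to the route at 25.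

Step 14. During the time needed to cleave the hindered secondary silyl ether, acid may add the freed C7 or C8a hydroxyl (or HCl or methanol) across the prenyl double bond. The fallback unmasks the molecule in two stages without free Brønsted acid. It sets out from 26. TMSOTf and 2,2′-bipyridyl (CH2Cl2, 0 °C) convert the three aryl MOM ethers into the tris(trimethylsilyl) ether F7. Aqueous work-up hydrolyses F7 to 27, which should close to 28 on brief contact with silica gel or a trace of AcOH; 28 is isolated this time. HF·pyridine in THF/pyridine (0 °C → rt) then removes the TBS ether and arrives at 29.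

**Further compounds**
F1 | step 6 | 3-(triisopropylsilyloxy)cyclobut-2-en-1-one | O=C1CC(O[Si](C(C)C)(C(C)C)C(C)C)=C1
F2 | step 6 | 2-[(2S)-2-(tert-butyldimethylsilyloxy)-3-methylbutyl]-3,5-bis(triisopropylsilyloxy)phenol | Oc1cc(O[Si](C(C)C)(C(C)C)C(C)C)cc(O[Si](C(C)C)(C(C)C)C(C)C)c1C[C@H](O[Si](C)(C)C(C)(C)C)C(C)C
F3 | step 6 | 2-[(2S)-2-(tert-butyldimethylsilyloxy)-3-methylbutyl]-1-methoxy-3,5-bis(triisopropylsilyloxy)benzene | COc1cc(O[Si](C(C)C)(C(C)C)C(C)C)cc(O[Si](C(C)C)(C(C)C)C(C)C)c1C[C@H](O[Si](C)(C)C(C)(C)C)C(C)C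
F4 | step 6 | 4-[(2S)-2-(tert-butyldimethylsilyloxy)-3-methylbutyl]-5-methoxybenzene-1,3-diol | COc1cc(O)cc(O)c1C[C@H](O[Si](C)(C)C(C)(C)C)C(C)C
F5 | step 6 | 2-[(2S)-2-(tert-butyldimethylsilyloxy)-3-methylbutyl]-1-methoxy-3,5-bis(methoxymethoxy)benzene | COc1cc(OCOC)cc(OCOC)c1C[C@H](O[Si](C)(C)C(C)(C)C)C(C)C
F6 | step 12 | 1-{3-[(2S)-2-(tert-butyldimethylsilyloxy)-3-methylbutyl]-2-methoxy-4,6-bis(methoxymethoxy)-5-(3-methylbut-2-enyl)phenyl}ethan-1-one | COc1c(C(C)=O)c(OCOC)c(CC=C(C)C)c(OCOC)c1C[C@H](O[Si](C)(C)C(C)(C)C)C(C)C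
F7 | step 14 | 1-{3-[(2S)-2-(tert-butyldimethylsilyloxy)-3-methylbutyl]-2-methoxy-5-(3-methylbut-2-enyl)-4,6-bis(trimethylsilyloxy)phenyl}-3-(dimethylamino)-2-[4-(trimethylsilyloxy)phenyl]prop-2-en-1-one | COc1c(C(=O)C(=CN(C)C)c2ccc(O[Si](C)(C)C)cc2)c(O[Si](C)(C)C)c(CC=C(C)C)c(O[Si](C)(C)C)c1C[C@H](O[Si](C)(C)C(C)(C)C)C(C)C
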